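# Proposed total synthesis of CNP0149198.0 by a late [3+3] construction of the hexasubstituted benzene ring

## Analysis of the target

- **Structure.** The target (18, C25H32O7) has two rings joined by one CH2 group.
  - Ring A is a hexasubstituted benzene: C1 (CH2 bridge), C2 (OH), C3 (prenyl), C4 (OH), C5 (2-methylpropanoyl), C6 (OMe).
  - Ring B is a 4-hydroxy-2H-pyran-2-one: O1', C2' (C=O), C3' (bridge), C4' (OH), C5' (methyl), C6' (ethyl).
- **Stereochemistry.** There is no stereocentre, and the prenyl alkene carries two identical methyl groups. The problem is purely one of constitution: six different substituents must stand in one fixed order on ring A.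
- **Hardest detail.** The single methyl ether sits on the C6 oxygen, ortho to the acyl group and next to the bridge. The more acidic and more accessible hydroxyls (C4'–OH of ring B, and C2–OH para to the acyl group) stay free, so a late methylation cannot find C6–OH.
- **Feature on which the plan rests.**
  - Around ring A the O-bearing carbons (C2, C4, C6) alternate with the C-bearing ones (C1, C3, C5).
  - The segment C2–C3–C4 is the enol form of a 2-prenylmalonyl unit and is locally symmetric.
  - The segment C5–C6–C1, together with the acyl carbonyl, is the methyl enol ether of a β-diketone.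
  - The bridge CH2–C1–C6–C5 is an unbranched four-carbon chain hanging on the nucleophilic C3' of ring B.
- **Sensitive groups.**
  - The prenyl group lies between two phenols, so acid closes a chroman or adds HX.
  - Ring B is an ambident vinylogous acid.
  - The arene is electron-rich.
  - The doubly vinylogous CH2 bridge can ionise by retro-Michael cleavage and scramble on heating with acid or base.
- **Consequence.** The end game has to be short and mild.

## Retrosynthetic reasoning

**18 to 10 + 15 (bonds C1–C2 and C4–C5, ring A).**
- Ring A is cut at the two bonds that flank the malonyl-type segment C2–C3–C4.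
- This releases the symmetric dielectrophile 15 and the diene 10. Diene 10 already carries ring B, the bridge, the C6 methoxy group and the acyl group.
- The cut is made here because 15 has two equivalent acyl groups, so no orientation problem can arise. In addition, the methyl ether is present before the ring exists, so it never has to be placed on a phenol.
- The forward reaction must acylate C1 first (giving 16), then close C5 onto the second acyl carbon and aromatise (giving 17, then 18).

**15 to 14, 13, and 11 + 12.**
- The dichloride goes back through the diacid 14 and the diester 13 to a malonic ester alkylation of 11 with 12.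
- The prenyl group therefore enters by an SN2 reaction on an open chain, and not by C-alkylation of an ambident phenolate.

**10 to 9.**
- The diene is the bis-silyl derivative of the β-methoxy enone 9.
- One silyl group masks C4'–OH. The other fixes the extended enol, so that C1 becomes the nucleophilic terminus.

**9 to 8 (C6–OMe).**
- The methyl ether is traced to enol etherification of the β-diketone 8.
- The choice lies between a carbonyl flanked by a CH2 group and one flanked by an isopropyl group. This difference is much larger than any difference between the phenols of ring A.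

**8 to 6 + 7 (bond C5–acyl carbon).**
- A crossed Claisen-type acylation of the methyl group of ketone 6 with 7 installs the whole 2-methylpropanoyl group.

**6 to 4 + 5 (bond C3'–bridge).**
- The bridge is not made from a one-carbon electrophile between two rings.
- It is the terminal carbon of 5, taken up in a Michael addition of 4. Compound 5 thus supplies the bridge carbon and C1, C6 and C5 of ring A in one step.

**4 to 2 + 3, and 2 to 1.**
- Ring B comes from the C,O-diacylation of the enol silane 2 of the symmetric ketone 1 with 3.
- Both rings of the target are therefore closed with a malonyl dichloride: ring B through C and O, ring A through C and C.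

## Alternatives that were turned down

**Alternative 1: the textbook disconnection, cutting the bridge at C1–CH2.**
- *Forward key step.* Compound 4 is condensed with a one-carbon electrophile at the aldehyde oxidation level. This gives 6-ethyl-5-methyl-3-methylidene-2H-pyran-2,4(3H)-dione A2. A2 is trapped at the only free ring position of 1-[2,4-dihydroxy-6-methoxy-3-(3-methylbut-2-en-1-yl)phenyl]-2-methylpropan-1-one A1.
- *Why turned down.*
  - The step itself is sound, but it moves the whole difficulty into A1.
  - The five substituents of A1 must be placed one after another on a preformed phloroglucinol ring whose positions differ only slightly.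
  - Acylation can go between two hydroxyls, or between a hydroxyl and the methoxy group.
  - C-prenylation competes with O-prenylation, double prenylation and attack at the position meant for the bridge.
  - In the union, two carbon nucleophiles compete for one electrophile, so self-coupling of either partner is built in.
  - It is also the route that would be drawn first.

**Alternative 2: an aryne at C4–C5 of ring A.**
- *Forward key step.* Fluoride releases the aryne A4 from the silyl triflate A3, in which both other hydroxyls are protected as methoxymethyl ethers. The aryne inserts into the C–O bond of the carboxylic acid that carries the isopropyl group.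
- *Orientation.* The C6 methoxy group polarises the triple bond. The carboxylate oxygen adds at C4, and the aryl anion at C5 picks up the acyl group, which is the correct orientation.
- *Why turned down.*
  - A3 is itself a fully substituted benzene whose six groups would need the same stepwise substitution chemistry as A1, plus two protections.
  - The prenyl group at C3 offers allylic hydrogens right beside the triple bond for an intramolecular ene reaction.
  - The step adds only two of the six substituents.

**Alternative 3: a biomimetic Claisen fold of a pyranone-masked tetraketide.**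
- *Forward key step.* In the bis-pyranone A5, base such as Mg(OMe)2 or KOH makes the side-chain CH2 (future C5) attack the lactone carbonyl (future C4). The ring oxygen is expelled, giving the O-demethyl compound A6.
- *Why turned down.*
  - The oxygen on C6 is released as a phenoxide among four acidic hydroxyls. It is one of the two that are chelated to the acyl group, so it is among the last to be methylated.
  - A5 is as hard to make as the target.
  - The aldol folding mode competes with the Claisen mode.

Key step: step 10

Assumption: the target is taken as the 4-hydroxy-2H-pyran-2-one tautomer. Compounds 2, 10 and 16 are mixtures of geometric isomers or stereoisomers whose configuration is lost in the next event, so their SMILES carry no stereo descriptors.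

## Route

Step 1
Reactants: 1 pentan-3-one
Product: 2 3-(trimethylsilyloxy)pent-2-ene (E/Z mixture)
Conditions: Me3SiOTf (1.1 equiv), Et3N (1.3 equiv), Et2O, 0 °C to rt
Reagents that add atoms: trimethylsilyl trifluoromethanesulfonate, C[Si](C)(C)OS(=O)(=O)C(F)(F)F
Why: Soft enolisation of a symmetric ketone, so only one constitution of the enol silane is possible. The alkene geometry is lost in step 2.

Step 2
Reactants: 2 3-(trimethylsilyloxy)pent-2-ene; 3 propanedioyl dichloride (malonyl dichloride)
Product: 4 6-ethyl-4-hydroxy-5-methyl-2H-pyran-2-one
Conditions: Et2O, −78 °C to rt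
Reagents that add atoms: none
Why: Effenberger pyranone synthesis: the enol silane carbon is acylated by one acyl chloride, and the enol oxygen of the resulting β-diketone closes ring B on the second. Both partners are symmetric, so one pyranone results, with ethyl at C6' and methyl at C5'.

Step 3
Reactants: 4 6-ethyl-4-hydroxy-5-methyl-2H-pyran-2-one; 5 but-3-en-2-one
Product: 6 6-ethyl-4-hydroxy-5-methyl-3-(3-oxobutyl)-2H-pyran-2-one (in equilibrium with its cyclic hemiketal)
Conditions: 5 (1.5 equiv), Et3N (0.2 equiv), MeOH, 50 °C
Reagents that add atoms: none
Why: Michael addition of the vinylogous acid through C3', its only free nucleophilic carbon, as in the additions of 4-hydroxycoumarins and 4-hydroxypyranones to enones. C3' is then fully substituted, so the reaction stops after one addition.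

Step 4
Reactants: 6 6-ethyl-4-hydroxy-5-methyl-3-(3-oxobutyl)-2H-pyran-2-one; 7 2-methylpropanoyl chloride
Product: 8 6-ethyl-4-hydroxy-5-methyl-3-(6-methyl-3,5-dioxoheptyl)-2H-pyran-2-one
Conditions: LiN(SiMe3)2 (3.1 equiv), THF, −78 °C; 7 (1.05 equiv), −78 to −20 °C; 1 M HCl
Reagents that add atoms: none
Why: Crossed Claisen-type C-acylation of the kinetic lithium enolate at the methyl group, with the third equivalent of base taking up the acidic proton of the new β-diketone. The lithium pyranonate is inert, disfavours deprotonation at the CH2 group close to it, and cannot leave in a retro-Michael reaction.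

Step 5
Reactants: 8 6-ethyl-4-hydroxy-5-methyl-3-(6-methyl-3,5-dioxoheptyl)-2H-pyran-2-one
Product: 9 6-ethyl-4-hydroxy-3-[(3E)-3-methoxy-6-methyl-5-oxohept-3-en-1-yl]-5-methyl-2H-pyran-2-one
Conditions: HC(OMe)3 (3 equiv), TsOH·H2O (5 mol %), MeOH, rt; Et3N quench before concentration
Reagents that add atoms: trimethyl orthoformate, COC(OC)OC
Why: Standard acid-catalysed enol etherification of a β-diketone by ketalisation and loss of methanol. The carbonyl beside the CH2 group is attacked in preference to the one shielded by isopropyl, and it is the only one the C4' hydroxyl can assist through a six-membered mixed ketal, so the methoxy group should end on the future C6. At room temperature the hindered vinylogous acid of ring B should stay unetherified.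

Step 6
Reactants: 9 6-ethyl-4-hydroxy-3-[(3E)-3-methoxy-6-methyl-5-oxohept-3-en-1-yl]-5-methyl-2H-pyran-2-one
Product: 10 6-ethyl-3-[3-methoxy-6-methyl-5-(trimethylsilyloxy)hepta-2,4-dien-1-yl]-5-methyl-4-(trimethylsilyloxy)-2H-pyran-2-one
Conditions: Me3SiOTf (2.3 equiv), Et3N (3 equiv), Et2O, 0 °C to rt; pentane extraction under Ar, used crude
Reagents that add atoms: trimethylsilyl trifluoromethanesulfonate, C[Si](C)(C)OS(=O)(=O)C(F)(F)F
Why: Soft enolisation to a silyl dienol ether, as in the preparation of oxygenated dienes from β-methoxy enones and enoates, with C4'–OH silylated in the same operation. The bulky amine should take a proton from the accessible CH2 group (future C1) rather than from the tertiary isopropyl C–H, whose loss would give a strained tetrasubstituted enol silane.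

Step 7
Reactants: 11 diethyl propanedioate; 12 1-bromo-3-methylbut-2-ene
Product: 13 diethyl 2-(3-methylbut-2-en-1-yl)propanedioate
Conditions: NaH, THF, 0 °C; 12, 0 °C to rt (11 in excess)
Reagents that add atoms: none
Why: Malonic ester alkylation by SN2 displacement on a primary allylic bromide. The excess of 11 suppresses dialkylation.

Step 8
Reactants: 13 diethyl 2-(3-methylbut-2-en-1-yl)propanedioate
Product: 14 2-(3-methylbut-2-en-1-yl)propanedioic acid
Conditions: KOH (2.5 equiv), EtOH–H2O, rt; cold 1 M HCl to pH 2
Reagents that add atoms: potassium hydroxide, [K+].[OH-]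
Why: Ester saponification. Cold and brief acidification avoids decarboxylation and acid-induced lactonisation onto the prenyl alkene.

Step 9
Reactants: 14 2-(3-methylbut-2-en-1-yl)propanedioic acid
Product: 15 2-(3-methylbut-2-en-1-yl)propanedioyl dichloride
Conditions: (COCl)2 (2.4 equiv), DMF (cat.), CH2Cl2, 0 °C to rt; volatiles removed, used crude
Reagents that add atoms: oxalyl chloride, O=C(Cl)C(=O)Cl
Why: Acid chloride formation through the Vilsmeier-type chloroiminium catalyst. All by-products are gases, and the low temperature keeps HCl from adding to the trisubstituted alkene.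

Step 10
Reactants: 10 6-ethyl-3-[3-methoxy-6-methyl-5-(trimethylsilyloxy)hepta-2,4-dien-1-yl]-5-methyl-4-(trimethylsilyloxy)-2H-pyran-2-one; 15 2-(3-methylbut-2-en-1-yl)propanedioyl dichloride
Product: 18 6-ethyl-4-hydroxy-3-{[2,4-dihydroxy-6-methoxy-3-(3-methylbut-2-en-1-yl)-5-(2-methylpropanoyl)phenyl]methyl}-5-methyl-2H-pyran-2-one (target), via keto acid chloride 16 (not isolated), via ring B silyl ether 17 (not isolated)
Conditions: 15 (1.0 equiv), CH2Cl2, −78 to 0 °C; Et3N (1.1 equiv), 0 °C to rt; citric acid, MeOH–H2O, rt
Reagents that add atoms: none
Why: Proposed new method: the diene terminus C1 of 10, which receives the push of both the silyloxy and the methoxy oxygen, should attack one acyl chloride of 15 with loss of the silyl group and give 16, a vinylogous Mukaiyama-type γ-acylation known for 1,3-bis(silyloxy)dienes and 1-methoxy-3-silyloxydienes with acid chlorides. Et3N then takes HCl from the β-keto acid chloride of 16, and the acylketene (or the acid chloride itself) is attacked by C5, the α-carbon of the β-methoxy enone and its natural nucleophilic site, which forms C4–C5. Ring A thus closes by a 6-(enolendo)-exo-trig C-acylation, which can equally be described as the 6π electrocyclisation of a dienylketene that ends a Danheiser benzannulation, and two enolisations then give the arene 17 as an irreversible sink before mild acid removes the silyl group from C4'–O. The closest known reaction types are the Effenberger α,α'-annulation of methyl enol ethers with malonyl dichloride and the biomimetic Claisen cyclisation of 3,5,7-trioxo esters to acylphloroglucinols; what is new is their combination on an open-chain diene that can aromatise and so keep its methoxy group. No stereocentre is set, because C1 and C3 of 16 are stereogenic only in passing. No orientation problem exists towards 15, because its two acyl groups are equivalent. C-closure over O-closure is secured by the substrate: the methyl group on the C6 oxygen blocks the lactonisation that free or silylated 1,3-dicarbonyl dienes undergo with malonyl dichlorides, the acyl oxygen could only close an eight-membered ring, and in ring B C3' is fully substituted and C4'–OH is silylated. The order of events (γ-carbon first, α-carbon second) is secured by the use of the silyl dienol ether in place of a metal dienolate.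

## Compound list

| No. | Name | SMILES | Role |
|---|---|---|---|
| 1 | pentan-3-one | CCC(=O)CC | starting material |
| 2 | 3-(trimethylsilyloxy)pent-2-ene | CC=C(CC)O[Si](C)(C)C | intermediate |
| 3 | propanedioyl dichloride | O=C(Cl)CC(=O)Cl | starting material |
| 4 | 6-ethyl-4-hydroxy-5-methyl-2H-pyran-2-one | CCc1oc(=O)cc(O)c1C | intermediate |
| 5 | but-3-en-2-one | CC(=O)C=C | starting material |
| 6 | 6-ethyl-4-hydroxy-5-methyl-3-(3-oxobutyl)-2H-pyran-2-one | CCc1oc(=O)c(CCC(C)=O)c(O)c1C | intermediate |
| 7 | 2-methylpropanoyl chloride | CC(C)C(=O)Cl | starting material |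
| 8 | 6-ethyl-4-hydroxy-5-methyl-3-(6-methyl-3,5-dioxoheptyl)-2H-pyran-2-one | CCc1oc(=O)c(CCC(=O)CC(=O)C(C)C)c(O)c1C | intermediate |
| 9 | 6-ethyl-4-hydroxy-3-[(3E)-3-methoxy-6-methyl-5-oxohept-3-en-1-yl]-5-methyl-2H-pyran-2-one | CCc1oc(=O)c(CC/C(OC)=C\C(=O)C(C)C)c(O)c1C | intermediate |
| 10 | 6-ethyl-3-[3-methoxy-6-methyl-5-(trimethylsilyloxy)hepta-2,4-dien-1-yl]-5-methyl-4-(trimethylsilyloxy)-2H-pyran-2-one | CCc1oc(=O)c(CC=C(OC)C=C(O[Si](C)(C)C)C(C)C)c(O[Si](C)(C)C)c1C | intermediate |
| 11 | diethyl propanedioate | CCOC(=O)CC(=O)OCC | starting material |
| 12 | 1-bromo-3-methylbut-2-ene | CC(C)=CCBr | starting material |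
| 13 | diethyl 2-(3-methylbut-2-en-1-yl)propanedioate | CCOC(=O)C(CC=C(C)C)C(=O)OCC | intermediate |
| 14 | 2-(3-methylbut-2-en-1-yl)propanedioic acid | OC(=O)C(CC=C(C)C)C(=O)O | intermediate |
| 15 | 2-(3-methylbut-2-en-1-yl)propanedioyl dichloride | O=C(Cl)C(CC=C(C)C)C(=O)Cl | intermediate |
| 16 | 4-{[6-ethyl-5-methyl-2-oxo-4-(trimethylsilyloxy)-2H-pyran-3-yl]methyl}-5-methoxy-8-methyl-2-(3-methylbut-2-en-1-yl)-3,7-dioxonon-5-enoyl chloride | CCc1oc(=O)c(CC(C(=O)C(CC=C(C)C)C(=O)Cl)C(OC)=CC(=O)C(C)C)c(O[Si](C)(C)C)c1C | intermediate |
| 17 | 3-{[2,4-dihydroxy-6-methoxy-3-(3-methylbut-2-en-1-yl)-5-(2-methylpropanoyl)phenyl]methyl}-6-ethyl-5-methyl-4-(trimethylsilyloxy)-2H-pyran-2-one | CCc1oc(=O)c(Cc2c(O)c(CC=C(C)C)c(O)c(C(=O)C(C)C)c2OC)c(O[Si](C)(C)C)c1C | intermediate |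
| 18 | 6-ethyl-4-hydroxy-3-{[2,4-dihydroxy-6-methoxy-3-(3-methylbut-2-en-1-yl)-5-(2-methylpropanoyl)phenyl]methyl}-5-methyl-2H-pyran-2-one | CCc1oc(=O)c(Cc2c(O)c(CC=C(C)C)c(O)c(C(=O)C(C)C)c2OC)c(O)c1C | target |

## Step count and least certain steps

- Total step count: 10.
- Longest linear sequence: 7 (steps 1 to 6, then step 10). Steps 7 to 9 form the second branch.

**Step 10 (key step, Proposed new method).**
- *What may go wrong.*
  - The diene may attack through C5 instead of C1. The acyl oxygen could then lactonise onto the second acyl group.
  - Closure may go through the methoxy oxygen, with loss of its methyl group to chloride.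
  - The ketene may react intermolecularly before the ring closes.
  - HCl may add to the prenyl alkene, or the alkene may cyclise onto a new phenol.
- *Fallback (known chemistry only).* It sets out from 4 and comes back at 18.
  - 5-Methoxybenzene-1,3-diol is C-acylated with 7 and AlCl3 to 1-(2,4-dihydroxy-6-methoxyphenyl)-2-methylpropan-1-one F1, and the regioisomer is separated.
  - The phenolate of F1 is C-prenylated with 12 and aqueous KOH at 0 °C, between the two hydroxyls. This gives 1-[2,4-dihydroxy-6-methoxy-3-(3-methylbut-2-en-1-yl)phenyl]-2-methylpropan-1-one F2, the same compound as A1.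
  - F2, 4 and paraformaldehyde are then joined by the usual methylene-bridging condensation to give 18.

**Step 6.**
- *What may go wrong.* Enolisation may run towards the isopropyl methine instead of the CH2 group. That gives the cross-conjugated diene, whose nucleophilic terminus is the wrong carbon. At best this material is returned as 9 on work-up.
- *Fallback.* It sets out from 15 and comes back at 18. Ring A is built before the bridge, on a diene in which the competing sites are a methyl group and a tertiary methine.
  - 5-Methylhexane-2,4-dione is etherified with HC(OMe)3 and acid to (4E)-5-methoxy-2-methylhex-4-en-3-one F3.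
  - F3 is silylated with Me3SiOTf and Et3N to [(5-methoxy-2-methylhexa-3,5-dien-3-yl)oxy]trimethylsilane F4.
  - F4 is annulated with 15 under the conditions of step 10 to the ketone F2.
  - F2 is bridged to 4 with paraformaldehyde to give 18.

**Step 5.**
- *What may go wrong.* Site selectivity between the two carbonyl groups of 8 may be poor. The C4' hydroxyl of ring B may be slowly etherified under acid.
- *Fallback.* It sets out from 4 and comes back at 9. It fixes the position of the methoxy group through an alkyne and uses no acid.
  - Michael addition of 4 to acrolein gives 3-(6-ethyl-4-hydroxy-5-methyl-2-oxo-2H-pyran-3-yl)propanal F5, which rests as its lactol.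
  - Ohira–Bestmann homologation (K2CO3, MeOH) gives 3-(but-3-yn-1-yl)-6-ethyl-4-hydroxy-5-methyl-2H-pyran-2-one F6.
  - Double deprotonation with EtMgBr, followed by acylation with N-methoxy-N,2-dimethylpropanamide, gives 6-ethyl-4-hydroxy-5-methyl-3-(6-methyl-5-oxohept-3-yn-1-yl)-2H-pyran-2-one F7.
  - Conjugate addition of NaOMe in MeOH to the ynone can only place the methoxy group on the β-carbon, the future C6, and gives 9.

**Step 4.**
- *What may go wrong.* Some of the internal enolate may form. The enolate or the pyranonate may be O-acylated. The C6' ethyl group may be deprotonated by the excess base.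
- *Fallback.* It sets out from 4 and comes back at 8. It replaces steps 3 and 4 by a Michael addition to an acceptor that already holds the whole diketone.
  - The kinetic enolate of 3-methylbutan-2-one, made with LiN(SiMe3)2, is acylated with 3-chloropropanoyl chloride to 1-chloro-6-methylheptane-3,5-dione F8.
  - Et3N eliminates HCl in the presence of 4 to give 6-methylhept-1-ene-3,5-dione F9.
  - F9 is trapped in situ at C3' to give 8.

## Further compounds

F1 | step 10 | 1-(2,4-dihydroxy-6-methoxyphenyl)-2-methylpropan-1-one | CC(C)C(=O)c1c(O)cc(O)cc1OC
F2 | step 10 | 1-[2,4-dihydroxy-6-methoxy-3-(3-methylbut-2-en-1-yl)phenyl]-2-methylpropan-1-one | CC(C)C(=O)c1c(O)c(CC=C(C)C)c(O)cc1OC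
F3 | step 6 | (4E)-5-methoxy-2-methylhex-4-en-3-one | CC(C)C(=O)/C=C(/OC)C
F4 | step 6 | [(5-methoxy-2-methylhexa-3,5-dien-3-yl)oxy]trimethylsilane | CC(C)C(O[Si](C)(C)C)=CC(OC)=C
F5 | step 5 | 3-(6-ethyl-4-hydroxy-5-methyl-2-oxo-2H-pyran-3-yl)propanal | CCc1oc(=O)c(CCC=O)c(O)c1C
F6 | step 5 | 3-(but-3-yn-1-yl)-6-ethyl-4-hydroxy-5-methyl-2H-pyran-2-one | CCc1oc(=O)c(CCC#C)c(O)c1C
F7 | step 5 | 6-ethyl-4-hydroxy-5-methyl-3-(6-methyl-5-oxohept-3-yn-1-yl)-2H-pyran-2-one | CCc1oc(=O)c(CCC#CC(=O)C(C)C)c(O)c1C
F8 | step 4 | 1-chloro-6-methylheptane-3,5-dione | CC(C)C(=O)CC(=O)CCCl
F9 | step 4 | 6-methylhept-1-ene-3,5-dione | CC(C)C(=O)CC(=O)C=C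
A1 | alternative 1 | 1-[2,4-dihydroxy-6-methoxy-3-(3-methylbut-2-en-1-yl)phenyl]-2-methylpropan-1-one | CC(C)C(=O)c1c(O)c(CC=C(C)C)c(O)cc1OC
A2 | alternative 1 | 6-ethyl-5-methyl-3-methylidene-2H-pyran-2,4(3H)-dione | CCC1=C(C)C(=O)C(=C)C(=O)O1
A3 | alternative 2 | 4-{[6-ethyl-4-(methoxymethoxy)-5-methyl-2-oxo-2H-pyran-3-yl]methyl}-5-methoxy-3-(methoxymethoxy)-2-(3-methylbut-2-en-1-yl)-6-(trimethylsilyl)phenyl trifluoromethanesulfonate | CCc1oc(=O)c(Cc2c(OCOC)c(CC=C(C)C)c(OS(=O)(=O)C(F)(F)F)c([Si](C)(C)C)c2OC)c(OCOC)c1C
A4 | alternative 2 | aryne of ring A with the triple bond between C4 and C5 (both hydroxyls as methoxymethyl ethers) | COC1=C(Cc2c(OCOC)c(C)c(CC)oc2=O)C(OCOC)=C(CC=C(C)C)C#C1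
A5 | alternative 3 | 6-ethyl-4-hydroxy-3-{[4-hydroxy-2-(3-methyl-2-oxobutyl)-5-(3-methylbut-2-en-1-yl)-6-oxo-6H-pyran-3-yl]methyl}-5-methyl-2H-pyran-2-one | CCc1oc(=O)c(Cc2c(O)c(CC=C(C)C)c(=O)oc2CC(=O)C(C)C)c(O)c1C
A6 | alternative 3 | 6-ethyl-4-hydroxy-5-methyl-3-{[2,4,6-trihydroxy-3-(3-methylbut-2-en-1-yl)-5-(2-methylpropanoyl)phenyl]methyl}-2H-pyran-2-one | CCc1oc(=O)c(Cc2c(O)c(CC=C(C)C)c(O)c(C(=O)C(C)C)c2O)c(O)c1C
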